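## Retrosynthetic overview
1. 20 ⇐ 19 (15-deoxy compound). The last step is a C15–H allylic hydroxylation, so O15 never needs a protecting group.
2. 19 ⇐ 17 by the C6–C7 bond. One visible-light chromium allylation closes the ten-membered carbocycle and the trans-γ-lactone together and sets C6 and C7.
3. 17 ⇐ dialdehyde 14 + methyl propiolate 15 (C11–C13). 14 ⇐ furanone alcohol 11 + (R)-2-methylbutanoic acid 12.
4. 11 ⇐ lactone 6 + enyne 8. Acetylide opening of the lactone makes C1–C2 and frees O8, and a 5-endo O10→C3 closure then gives the furanone.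
5. 6 ⇐ 1. C8 is bought, and C10 is built by two enolate reactions anti to the C8 side chain. Ring order: furanone first, then carbocycle and lactone together.

Assumption: 1, 7, 12 and 15 are catalogue compounds (1 and 12 as single enantiomers). Germacrane numbering is used throughout: C1 ketone, C2=C3, C4=C5, C6 lactone carbinol, C7, C8 ester carbinol, C9, C10 quaternary, C11=C13, C12 lactone C=O, C14, C15.

## Route

Step 1
Reactants: 1 (R)-5-(hydroxymethyl)dihydrofuran-2(3H)-one
Product: 2 (R)-5-[(triethylsilyloxy)methyl]dihydrofuran-2(3H)-one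
Conditions: TESCl, imidazole, CH2Cl2, 0 °C to rt
Reagents that add atoms: chlorotriethylsilane CC[Si](Cl)(CC)CC
Why: Standard silylation of a primary alcohol, in which TES survives the enolate and acetylide chemistry, is oxidised off directly in step 7, and leaves the bought centre C8 untouched.

Step 2
Reactants: 2 (R)-5-[(triethylsilyloxy)methyl]dihydrofuran-2(3H)-one
Product: 4 (3S,5R)-3-methyl-5-[(triethylsilyloxy)methyl]dihydrofuran-2(3H)-one, via lithium enolate 3 (not isolated)
Conditions: LDA, THF, −78 °C; MeI, −78 to −40 °C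
Reagents that add atoms: iodomethane CI
Why: Kinetic lactone enolate alkylation (SN2 on MeI) brings in C14, and although MeI enters anti to the C8 side chain, this C10–H centre is planarised again in step 3, so its ratio does not matter.

Step 3
Reactants: 4 (3S,5R)-3-methyl-5-[(triethylsilyloxy)methyl]dihydrofuran-2(3H)-one
Product: 6 (3S,5R)-3-hydroxy-3-methyl-5-[(triethylsilyloxy)methyl]dihydrofuran-2(3H)-one, via potassium enolate 5 (not isolated)
Conditions: KHMDS, THF, −78 °C; (±)-2-(phenylsulfonyl)-3-phenyloxaziridine, −78 °C; AcOH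
Reagents that add atoms: (±)-2-(phenylsulfonyl)-3-phenyloxaziridine O=S(=O)(c1ccccc1)N1OC1c1ccccc1
Why: In this Davis-type electrophilic α-hydroxylation of the fully substituted enolate, the bulky racemic (so stereochemically silent) oxaziridine attacks the face anti to the CH2OTES group on C8, which places O10 trans to C7 and sets the quaternary centre as 10S by 1,3-substrate control.

Step 4
Reactants: 7 (Z)-3-methylpent-2-en-4-yn-1-ol
Product: 8 (Z)-triethyl[(3-methylpent-2-en-4-yn-1-yl)oxy]silane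
Conditions: TESCl, imidazole, CH2Cl2, 0 °C
Reagents that add atoms: chlorotriethylsilane CC[Si](Cl)(CC)CC
Why: Silylation of O6 stops the (Z)-enynol from cycloisomerising to a furan once the alkyne becomes an ynone, and it puts the same Swern-labile group on O6 as on O7.

Step 5
Reactants: 6 (3S,5R)-3-hydroxy-3-methyl-5-[(triethylsilyloxy)methyl]dihydrofuran-2(3H)-one; 8 (Z)-triethyl[(3-methylpent-2-en-4-yn-1-yl)oxy]silane
Product: 11 (S)-2-[(R)-2-hydroxy-3-(triethylsilyloxy)propyl]-2-methyl-5-[(Z)-4-(triethylsilyloxy)but-2-en-2-yl]furan-3(2H)-one, via lithium acetylide 9 (not isolated), via hydroxy ynone 10 (not isolated)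
Conditions: 8 (2.6 equiv), n-BuLi (2.5 equiv), THF, −78 °C; add 6, −78 to −30 °C; AcOH; crude in toluene, (4-CF3C6H4)3PAuCl/AgOTf (5 mol %), rt
Reagents that add atoms: none
Why: Acetylide addition to the lactone stops at the lactolate (C1–C2 bond; the first equivalent only deprotonates O10–H) and frees O8 on work-up, after which gold(I)-catalysed 5-endo-dig attack of the tertiary O10–H on C3 of the α′-hydroxy ynone gives the 3(2H)-furanone without touching C8, C10 or the Z-alkene.

Step 6
Reactants: 11 (S)-2-[(R)-2-hydroxy-3-(triethylsilyloxy)propyl]-2-methyl-5-[(Z)-4-(triethylsilyloxy)but-2-en-2-yl]furan-3(2H)-one; 12 (R)-2-methylbutanoic acid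
Product: 13 (R)-1-{(S)-2-methyl-3-oxo-5-[(Z)-4-(triethylsilyloxy)but-2-en-2-yl]-2,3-dihydrofuran-2-yl}-3-(triethylsilyloxy)propan-2-yl (R)-2-methylbutanoate
Conditions: DCC, DMAP (cat.), CH2Cl2, 0 °C to rt
Reagents that add atoms: none
Why: Steglich esterification acylates the only free hydroxyl (O8) with retention at C8, and the bought α-centre of the simple alkanoic acid does not racemise under these mild conditions.

Step 7
Reactants: 13 (R)-1-{(S)-2-methyl-3-oxo-5-[(Z)-4-(triethylsilyloxy)but-2-en-2-yl]-2,3-dihydrofuran-2-yl}-3-(triethylsilyloxy)propan-2-yl (R)-2-methylbutanoate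
Product: 14 (R)-1-{(S)-2-methyl-3-oxo-5-[(Z)-4-oxobut-2-en-2-yl]-2,3-dihydrofuran-2-yl}-3-oxopropan-2-yl (R)-2-methylbutanoate
Conditions: (COCl)2, DMSO, CH2Cl2, −78 to −35 °C; Et3N, −78 to 0 °C; used crude
Reagents that add atoms: none
Why: Swern conditions oxidise primary TES ethers directly to aldehydes (activated DMSO displaces silicon), so both termini are deprotected and oxidised in one operation, and the cold amine stage keeps the Z-enal and the α-acyloxy centre C8 intact.

Step 8
Reactants: 14 (R)-1-{(S)-2-methyl-3-oxo-5-[(Z)-4-oxobut-2-en-2-yl]-2,3-dihydrofuran-2-yl}-3-oxopropan-2-yl (R)-2-methylbutanoate; 15 methyl propiolate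
Product: 17 methyl (4R)-3-hydroxy-2-methylidene-4-{[(R)-2-methylbutanoyl]oxy}-5-{(S)-2-methyl-3-oxo-5-[(Z)-4-oxobut-2-en-2-yl]-2,3-dihydrofuran-2-yl}pentanoate (C7 epimers), via vinylalane 16 (not isolated)
Conditions: DIBAL-H, NMO, THF, 0 °C; 15, 0 °C; add to 14 (1.1 equiv of 16), −78 to −30 °C; cold buffered work-up
Reagents that add atoms: none
Why: 1,4-Hydroalumination of the propiolate gives the α-aluminoacrylate, which adds 1,2 (a Baylis–Hillman-type adduct made under non-basic conditions) to the much more electrophilic α-acyloxy aldehyde rather than to the β,β-disubstituted vinylogous enal, and the new C7 carbinol centre is a mixture that step 9 erases.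

Step 9
Reactants: 17 methyl (4R)-3-hydroxy-2-methylidene-4-{[(R)-2-methylbutanoyl]oxy}-5-{(S)-2-methyl-3-oxo-5-[(Z)-4-oxobut-2-en-2-yl]-2,3-dihydrofuran-2-yl}pentanoate
Product: 19 (4Z,6R,7R,8R,10S)-8-[(R)-2-methylbutanoyloxy]-1-oxo-3,10-epoxygermacra-2,4,11(13)-trien-12,6-olide, via macrocyclic hydroxy ester 18 (not isolated)
Conditions: 17 (3 mM), PPh3 (1.5 equiv), CrCl3·3THF (20 mol %), 4CzIPN (3 mol %), 2,6-lutidine (1 equiv), degassed DMF, 450 nm LEDs, 25 °C; then PPTS (cat.), CH2Cl2
Reagents that add atoms: none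
Why: Proposed new method: this is a phosphine-mediated deoxygenative Nozaki–Hiyama allylation under chromium/photoredox dual catalysis, in which excited 4CzIPN (+1.35 V) oxidises PPh3 (+0.98 V), the only free OH (on C7) traps the phosphine radical cation, the phosphoranyl radical β-scissions to Ph3P=O and the 2-(methoxycarbonyl)allyl radical, Cr(II) captures that radical at C13, the σ-allylchromium(III) adds through C7 to the tethered C6 aldehyde in a closed chair (C5 and C8 both equatorial give the anti adduct and hence the trans-lactone, while A1,3 strain with the ester holds H8 in the alkene plane so the aldehyde arrives anti to C9 and 8R relays to 6R,7R), the proton released on phosphoranyl formation frees the alkoxide, and 4CzIPN•− (−1.21 V, too weak to reduce the dienal) returns Cr(III) (−0.65 V) to Cr(II) so the step is redox-neutral; the closest known reaction types are dual photoredox/chromium allylation of aldehydes with oxidatively generated allyl radicals, photoredox phosphoranyl-radical C–O scission of benzylic alcohols, and stoichiometric CrCl2 closure of germacranolides from ω-formyl 2-(bromomethyl)acrylates.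

Step 10
Reactants: 19 (4Z,6R,7R,8R,10S)-8-[(R)-2-methylbutanoyloxy]-1-oxo-3,10-epoxygermacra-2,4,11(13)-trien-12,6-olide
Product: 20 (4Z,6R,7R,8R,10S)-15-hydroxy-8-[(R)-2-methylbutanoyloxy]-1-oxo-3,10-epoxygermacra-2,4,11(13)-trien-12,6-olide
Conditions: SeO2 (0.3 equiv), t-BuOOH (3 equiv), CH2Cl2, 0 °C to rt
Reagents that add atoms: tert-butyl hydroperoxide CC(C)(C)OO (its oxygen reaches C15 by way of selenium dioxide O=[Se]=O)
Why: In this selenium dioxide allylic hydroxylation (ene reaction then [2,3]-shift, t-BuOOH as terminal oxidant), C15 is the only allylic CH3 and sits on the more substituted end of C4=C5, the acceptor alkenes C2=C3 and C11=C13 are inert as in known oxidations of α-methylene-lactone germacranolides, and no stereocentre is touched.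

## Compound list
1 | (R)-5-(hydroxymethyl)dihydrofuran-2(3H)-one | OC[C@H]1CCC(=O)O1 | starting material
2 | (R)-5-[(triethylsilyloxy)methyl]dihydrofuran-2(3H)-one | CC[Si](CC)(CC)OC[C@H]1CCC(=O)O1 | intermediate
3 | lithium enolate of 2 | CC[Si](CC)(CC)OC[C@H]1CC=C(O[Li])O1 | intermediate
4 | (3S,5R)-3-methyl-5-[(triethylsilyloxy)methyl]dihydrofuran-2(3H)-one (major trans epimer) | CC[Si](CC)(CC)OC[C@H]1C[C@H](C)C(=O)O1 | intermediate
5 | potassium enolate of 4 | CC[Si](CC)(CC)OC[C@H]1CC(C)=C(O[K])O1 | intermediate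
6 | (3S,5R)-3-hydroxy-3-methyl-5-[(triethylsilyloxy)methyl]dihydrofuran-2(3H)-one | CC[Si](CC)(CC)OC[C@H]1C[C@](C)(O)C(=O)O1 | intermediate
7 | (Z)-3-methylpent-2-en-4-yn-1-ol | C#C/C(C)=C\CO | starting material
8 | (Z)-triethyl[(3-methylpent-2-en-4-yn-1-yl)oxy]silane | C#C/C(C)=C\CO[Si](CC)(CC)CC | intermediate
9 | lithium acetylide of 8 | [Li]C#C/C(C)=C\CO[Si](CC)(CC)CC | intermediate
10 | (2R,4S,8Z)-2,4-dihydroxy-4,8-dimethyl-1,10-bis(triethylsilyloxy)dec-8-en-6-yn-5-one | CC[Si](CC)(CC)OC[C@H](O)C[C@](C)(O)C(=O)C#C/C(C)=C\CO[Si](CC)(CC)CC | intermediate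
11 | (S)-2-[(R)-2-hydroxy-3-(triethylsilyloxy)propyl]-2-methyl-5-[(Z)-4-(triethylsilyloxy)but-2-en-2-yl]furan-3(2H)-one | CC[Si](CC)(CC)OC[C@H](O)C[C@]1(C)OC(=CC1=O)/C(C)=C\CO[Si](CC)(CC)CC | intermediate
12 | (R)-2-methylbutanoic acid | CC[C@@H](C)C(=O)O | starting material
13 | O8-(R)-2-methylbutanoate of 11 | CC[Si](CC)(CC)OC[C@H](OC(=O)[C@H](C)CC)C[C@]1(C)OC(=CC1=O)/C(C)=C\CO[Si](CC)(CC)CC | intermediate
14 | C6,C7-dialdehyde (8R,10S,4Z) | O=C[C@H](OC(=O)[C@H](C)CC)C[C@]1(C)OC(=CC1=O)/C(C)=C\C=O | intermediate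
15 | methyl propiolate | C#CC(=O)OC | starting material
16 | methyl 2-(diisobutylalumanyl)acrylate | C=C(C(=O)OC)[Al](CC(C)C)CC(C)C | intermediate
17 | Baylis–Hillman-type allylic alcohol (C7 epimers, 8R,10S,4Z) | COC(=O)C(=C)C(O)[C@H](OC(=O)[C@H](C)CC)C[C@]1(C)OC(=CC1=O)/C(C)=C\C=O | intermediate
18 | macrocyclic 6-hydroxy methyl ester (seco-lactone of 19, same configurations) | COC(=O)C(=C)[C@H]1[C@H](O)/C=C(/C)C2=CC(=O)[C@](C)(C[C@H]1OC(=O)[C@H](C)CC)O2 | intermediate
19 | 15-deoxy compound | C=C1C(=O)O[C@@H]2/C=C(/C)C3=CC(=O)[C@](C)(C[C@@H](OC(=O)[C@H](C)CC)[C@@H]12)O3 | intermediate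
20 | CNP0307052.2 | C=C1C(=O)O[C@@H]2/C=C(/CO)C3=CC(=O)[C@](C)(C[C@@H](OC(=O)[C@H](C)CC)[C@@H]12)O3 | target

## Step count and risks
- **Total steps:** 10.
- **Longest linear sequence:** 9 (steps 1, 2, 3, 5, 6, 7, 8, 9, 10). Step 4 is the only side step.

**Step 9 (the new step).**
- Risks: Cr(II) may capture the allyl radical too slowly at high dilution. The allylchromium may lose the C8 acyloxy group by 1,4-elimination. The macrocyclic chair may select the wrong face. Energy transfer from 4CzIPN will scramble the enal geometry, but only the Z-isomer can close, so the E-isomer is recycled.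
- Fallback: this sets out from 17 and returns at 19, using known chemistry. PBr3 in Et2O at 0 °C converts 17 by SN2′ into the (Z)-allylic bromide F1. F1 is added by syringe pump to excess CrCl2 in THF/DMF, a stoichiometric Nozaki–Hiyama allylation. The resulting 18 lactonises to 19.

**Step 8.**
- Risks: the vinylalane may also attack the enal. The acyl group may shift from O8 to O7 in the aluminium alkoxide or on silica.
- Fallback: this sets out from 14 and returns at 17. Sodium thiophenolate is added to trimethyl 2-phosphonoacrylate. The resulting phosphonate anion olefinates only the aliphatic aldehyde of 14 (tandem Michael/Horner–Wadsworth–Emmons reaction) to give the allyl phenyl sulfide F2. mCPBA at −78 °C gives the allyl sulfoxide F3. Its Mislow–Evans [2,3]-shift in the presence of P(OMe)3 in MeOH delivers 17. No metal alkoxide is ever formed next to the ester on this path.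

**Step 10.**
- Risks: the C4=C5 alkene is conjugated to the furanone and may react sluggishly. Over-oxidation to the 15-aldehyde is also possible.
- Fallback: this sets out from 6 and returns at 20, with O15 brought in by the building block.
  - Bought 4-(tert-butyldimethylsilyloxy)but-2-yn-1-ol is reduced with Red-Al and quenched with I2 to the (Z)-iodoalkenol F4.
  - F4 is silylated with TESCl to the bis-silyl ether F5, which is coupled with ethynylzinc bromide under Pd(PPh3)4 to the enyne F6.
  - F6 replaces 8 in step 5 and gives, with 6, the furanone alcohol F7.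
  - Steps 6 to 9 then give the ester F8, the dialdehyde F9 (the TBS ether survives the Swern conditions), the allylic alcohol F10 and the 15-O-TBS macrolactone F11.
  - HF·pyridine frees 20.

Further compounds
F1 | step 9 | methyl (Z,4R)-2-(bromomethyl)-4-{[(R)-2-methylbutanoyl]oxy}-5-{(S)-2-methyl-3-oxo-5-[(Z)-4-oxobut-2-en-2-yl]-2,3-dihydrofuran-2-yl}pent-2-enoate | COC(=O)/C(CBr)=C/[C@H](OC(=O)[C@H](C)CC)C[C@]1(C)OC(=CC1=O)/C(C)=C\C=O
F2 | step 8 | methyl (Z,4R)-4-{[(R)-2-methylbutanoyl]oxy}-5-{(S)-2-methyl-3-oxo-5-[(Z)-4-oxobut-2-en-2-yl]-2,3-dihydrofuran-2-yl}-2-[(phenylsulfanyl)methyl]pent-2-enoate | COC(=O)/C(CSc1ccccc1)=C/[C@H](OC(=O)[C@H](C)CC)C[C@]1(C)OC(=CC1=O)/C(C)=C\C=O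
F3 | step 8 | sulfoxide of F2 (sulfur epimers) | COC(=O)/C(CS(=O)c1ccccc1)=C/[C@H](OC(=O)[C@H](C)CC)C[C@]1(C)OC(=CC1=O)/C(C)=C\C=O
F4 | step 10 | (Z)-4-(tert-butyldimethylsilyloxy)-3-iodobut-2-en-1-ol | OC/C=C(/CO[Si](C)(C)C(C)(C)C)I
F5 | step 10 | (Z)-1-(tert-butyldimethylsilyloxy)-2-iodo-4-(triethylsilyloxy)but-2-ene | CC[Si](CC)(CC)OC/C=C(/CO[Si](C)(C)C(C)(C)C)I
F6 | step 10 | (E)-3-[(tert-butyldimethylsilyloxy)methyl]-5-(triethylsilyloxy)pent-3-en-1-yne | CC[Si](CC)(CC)OC/C=C(/CO[Si](C)(C)C(C)(C)C)C#C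
F7 | step 10 | 15-(tert-butyldimethylsilyloxy) analogue of 11 | CC[Si](CC)(CC)OC[C@H](O)C[C@]1(C)OC(=CC1=O)/C(CO[Si](C)(C)C(C)(C)C)=C\CO[Si](CC)(CC)CC
F8 | step 10 | 15-(tert-butyldimethylsilyloxy) analogue of 13 | CC[Si](CC)(CC)OC[C@H](OC(=O)[C@H](C)CC)C[C@]1(C)OC(=CC1=O)/C(CO[Si](C)(C)C(C)(C)C)=C\CO[Si](CC)(CC)CC
F9 | step 10 | 15-(tert-butyldimethylsilyloxy) analogue of 14 | O=C[C@H](OC(=O)[C@H](C)CC)C[C@]1(C)OC(=CC1=O)/C(CO[Si](C)(C)C(C)(C)C)=C\C=O
F10 | step 10 | 15-(tert-butyldimethylsilyloxy) analogue of 17 (C7 epimers) | COC(=O)C(=C)C(O)[C@H](OC(=O)[C@H](C)CC)C[C@]1(C)OC(=CC1=O)/C(CO[Si](C)(C)C(C)(C)C)=C\C=O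
F11 | step 10 | 15-O-tert-butyldimethylsilyl ether of 20 | C=C1C(=O)O[C@@H]2/C=C(/CO[Si](C)(C)C(C)(C)C)C3=CC(=O)[C@](C)(C[C@@H](OC(=O)[C@H](C)CC)[C@@H]12)O3
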